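The terpene half is an isocamphane: spiro carbon C2′ lies between bridgehead C1′ and C3′Me2, and C1′–C6′–C5′–C4′–C7′ is an unsubstituted cyclopentane. A bornane delivers exactly this pattern when C6 migrates from C1 to C2. The key step is therefore the Wagner–Meerwein contraction of the cyclohexane ring of the exo-mesylate made from (1S)-camphor. In one operation it forms the cyclopentane, brings CMe2 next to the future spiro carbon and leaves a cleavable methylene there. A cation at C2′ would accept the phenol oxygen on its exo face, whereas the target has oxygen endo. C2′ is therefore set afterwards by exo attack of an acetylide on camphenilone, and C4 by face-selective hydrogenation.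

Key step: step 2

Remark on the reading of the target and on locants: chroman O1, C2 (= C2′, spiro), C3, C4, C4a–C8a; norbornane C1′–C7′. The SMILES is read as (1′R,2R,4S,4′S), that is O1 endo and C3 exo on C2′, with the isobutyl group on C4 cis to C3′Me2 across the pyran ring. Compounds 1–3 carry bornane locants C1–C10.

Step 1
Reactants: 1 (1S,4S)-(−)-camphor
Product: 2 (1S,2S,4S)-isoborneol (2-exo alcohol)
Conditions: LiAlH4, Et2O, 0 °C to rt; then H2O
Reagents that add atoms: none
Why: Hydride reduction under steric approach control: the C7 methyl syn to the carbonyl shields the exo face, so hydride should enter from the endo face and set C2 as the exo alcohol, whose C–O bond is antiperiplanar to C1–C6 (any endo epimer is removed by chromatography).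

Step 2
Reactants: 2 (1S,2S,4S)-isoborneol
Product: 5 (1S,4R)-(−)-camphene, via isobornyl mesylate 3 (not isolated), via isocamphyl cation 4 (not isolated)
Conditions: MsCl, pyridine, 0 °C, then 60 °C
Reagents that add atoms: none
Why: Mesylation gives 3, whose exo C2–O bond lies antiperiplanar to the C1–C6 σ bond, so ionisation is assisted and C6 moves from C1 to C2 (Wagner–Meerwein 1,2-shift) to give tertiary cation 4, from which pyridine removes a C10 proton (E1); the closest known reaction type is the classical isoborneol-to-camphene dehydration. No ring is closed by cyclisation: the suprafacial 1,2-alkyl shift contracts the bornane cyclohexane C1–C2–C3–C4–C5–C6 to the cyclopentane C2–C3–C4–C5–C6 (C1′, C7′, C4′, C5′, C6′ of the target) and at the same time expands the ring C1–C6–C5–C4–C7 to the six-membered ring C2′–C1′–C6′–C5′–C4′–C3′. The only new stereocentre, C1′ (old C2), is set by backside entry of C6 as the mesylate leaves (inversion, enforced by the cage), and C4′ (old C4) is untouched, so the absolute configuration of camphor is carried over. The step needs shift plus deprotonation to outrun the 6,2-hydride and 3,2-methyl (Nametkin) shifts, which would racemise, and the 1,3-elimination to tricyclene. The assisted exo leaving group and the basic, poorly ionising medium, which shortens the life of 4, should secure this. Commercial camphene is of low optical purity, so making it from enantiopure camphor is what secures the single enantiomer.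

Step 3
Reactants: 5 (1S,4R)-(−)-camphene
Product: 6 (1R,4S)-camphenilone
Conditions: O3, CH2Cl2–MeOH, −78 °C; then Me2S, −78 °C to rt
Reagents that add atoms: ozone, [O-][O+]=O
Why: Ozonolysis (Criegee mechanism) with reductive work-up cleaves the only C=C bond to the non-enolisable ketone, and no stereocentre is touched.

Step 4
Reactants: 6 (1R,4S)-camphenilone; 7 4-methylpent-1-yne
Product: 9 (1R,2R,4S)-3,3-dimethyl-2-exo-(4-methylpent-1-ynyl)bicyclo[2.2.1]heptan-2-endo-ol, via lithium acetylide 8 (not isolated)
Conditions: 7, n-BuLi, THF, −78 °C; then 6, −78 °C to rt; then H2O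
Reagents that add atoms: none
Why: 1,2-Addition of a slim lithium acetylide to a non-enolisable ketone: as in organolithium additions to fenchone, the nucleophile should enter from the exo face (the endo face is closed by the endo hydrogens on C5′/C6′ and the endo methyl), which sets C2′ with carbon exo and oxygen endo.

Step 5
Reactants: 10 5-fluorobenzene-1,3-diol
Product: 11 1,3-bis(benzyloxy)-5-fluorobenzene
Conditions: BnBr, K2CO3, DMF, 60 °C
Reagents that add atoms: benzyl bromide, BrCc1ccccc1
Why: Williamson ether synthesis (SN2) on both phenoxides, with no stereocentre involved.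

Step 6
Reactants: 11 1,3-bis(benzyloxy)-5-fluorobenzene
Product: 12 1,5-bis(benzyloxy)-3-fluoro-2-iodobenzene
Conditions: NIS, TFA (cat.), MeCN, 0 °C to rt
Reagents that add atoms: N-iodosuccinimide, O=C1CCC(=O)N1I
Why: Electrophilic aromatic iodination (SEAr) should go para to one benzyloxy group and ortho to the other, next to fluorine, rather than into the crowded site between the two benzyloxy groups.

Step 7
Reactants: 9 exo-alkynyl endo-carbinol; 12 1,5-bis(benzyloxy)-3-fluoro-2-iodobenzene
Product: 14 (1R,2S,4S)-2-exo-{(Z)-2-[2,4-bis(benzyloxy)-6-fluorophenyl]-4-methylpent-1-enyl}-3,3-dimethylbicyclo[2.2.1]heptan-2-endo-ol, via vinylalanate 13 (not isolated)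
Conditions: Red-Al, THF, 0 °C to rt; then 12, Pd(PPh3)4 (cat.), ZnCl2 (cat.), THF, 60 °C; then H2O
Reagents that add atoms: none
Why: Alkoxide-directed trans-hydroalumination places aluminium on the distal alkyne carbon C4 in a five-membered chelate (Al cis to C2′), and the Pd/Zn-cocatalysed Negishi-type coupling of this alkenylalane with 12 proceeds with retention, so the aryl group ends cis to the carbinol (Z).

Step 8
Reactants: 14 (Z)-aryl alkenol
Product: 15 (1′R,2S,4′S)-5,7-bis(benzyloxy)-3′,3′-dimethyl-4-(2-methylpropyl)spiro[chromene-2,2′-bicyclo[2.2.1]heptane] (O1 endo, C3 exo)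
Conditions: NaH, DMF, 80 °C
Reagents that add atoms: none
Why: Intramolecular SNAr (addition–elimination): the Z-alkene holds the alkoxide next to C–F, the two meta alkoxy groups stabilise the Meisenheimer adduct inductively, and because the C2′–O bond is never broken the spiro configuration is retained.

Step 9
Reactants: 15 spiro-2H-chromene
Product: 16 (1′R,2R,4S,4′S)-3′,3′-dimethyl-4-(2-methylpropyl)-3,4-dihydrospiro[chromene-2,2′-bicyclo[2.2.1]heptane]-5,7-diol
Conditions: H2 (5 bar), Pd/C, EtOAc–EtOH, rt
Reagents that add atoms: none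
Why: Heterogeneous syn-hydrogenation with concurrent benzyl ether hydrogenolysis: the exo methyl of C3′ eclipses C3 and covers one face of C3=C4, so hydrogen should arrive from the face of C1′–H and set C4 as S, with isobutyl cis to C3′Me2.

Step 10
Reactants: 16 spirochroman-5,7-diol
Product: 18 (1′R,2R,4S,4′S)-5,7-dihydroxy-3′,3′-dimethyl-4-(2-methylpropyl)-3,4-dihydrospiro[chromene-2,2′-bicyclo[2.2.1]heptane]-6,8-dicarbaldehyde (CNP0150011.1), via bis(iminium) salt 17 (not isolated)
Conditions: POCl3, DMF, MeCN, 0 °C to rt; then H2O, 40 °C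
Reagents that add atoms: N,N-dimethylformamide, CN(C)C=O; water, O
Why: Double Vilsmeier–Haack formylation at the only free, doubly activated positions C6 and C8; the endo C2′–O bond has no antiperiplanar σ-bond assistance for ionisation and should survive the mildly acidic medium, so no stereocentre changes.

Compound list
1 | (1S,4S)-(−)-camphor | CC1(C)[C@H]2CC[C@]1(C)C(=O)C2 | starting material
2 | (1S,2S,4S)-isoborneol (exo alcohol) | CC1(C)[C@H]2CC[C@]1(C)[C@@H](O)C2 | intermediate
3 | (1S,2S,4S)-isobornyl methanesulfonate | CC1(C)[C@H]2CC[C@]1(C)[C@@H](OS(C)(=O)=O)C2 | intermediate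
4 | isocamphyl cation (2,3,3-trimethylbicyclo[2.2.1]hept-2-yl cation, bridgeheads as in 5) | C[C+]1[C@@H]2CC[C@@H](C2)C1(C)C | intermediate
5 | (1S,4R)-(−)-camphene | C=C1[C@@H]2CC[C@@H](C2)C1(C)C | intermediate
6 | (1R,4S)-camphenilone (3,3-dimethylbicyclo[2.2.1]heptan-2-one) | O=C1[C@@H]2CC[C@@H](C2)C1(C)C | intermediate
7 | 4-methylpent-1-yne | C#CCC(C)C | starting material
8 | lithium 4-methylpent-1-ynide | [Li]C#CCC(C)C | intermediate
9 | (1R,2R,4S)-3,3-dimethyl-2-exo-(4-methylpent-1-ynyl)bicyclo[2.2.1]heptan-2-endo-ol | CC(C)CC#C[C@@]1(O)[C@@H]2CC[C@@H](C2)C1(C)C | intermediate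
10 | 5-fluorobenzene-1,3-diol | Oc1cc(O)cc(F)c1 | starting material
11 | 1,3-bis(benzyloxy)-5-fluorobenzene | Fc1cc(OCc2ccccc2)cc(OCc2ccccc2)c1 | intermediate
12 | 1,5-bis(benzyloxy)-3-fluoro-2-iodobenzene | Fc1cc(OCc2ccccc2)cc(OCc2ccccc2)c1I | intermediate
13 | sodium vinylalanate (five-membered O–Al–C4 chelate, two 2-methoxyethoxy ligands on Al, O endo on C2′) | CC(C)CC1=C[C@@]2(O[Al-]1(OCCOC)OCCOC)[C@@H]1CC[C@@H](C1)C2(C)C.[Na+] | intermediate
14 | (1R,2S,4S)-2-exo-{(Z)-2-[2,4-bis(benzyloxy)-6-fluorophenyl]-4-methylpent-1-enyl}-3,3-dimethylbicyclo[2.2.1]heptan-2-endo-ol | CC(C)C/C(=C/[C@@]1(O)[C@@H]2CC[C@@H](C2)C1(C)C)c1c(F)cc(OCc2ccccc2)cc1OCc1ccccc1 | intermediate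
15 | (1′R,2S,4′S)-5,7-bis(benzyloxy)-3′,3′-dimethyl-4-(2-methylpropyl)spiro[chromene-2,2′-bicyclo[2.2.1]heptane] | CC(C)CC1=C[C@@]2(Oc3cc(OCc4ccccc4)cc(OCc4ccccc4)c31)[C@@H]1CC[C@@H](C1)C2(C)C | intermediate
16 | (1′R,2R,4S,4′S)-3′,3′-dimethyl-4-(2-methylpropyl)-3,4-dihydrospiro[chromene-2,2′-bicyclo[2.2.1]heptane]-5,7-diol | CC(C)C[C@H]1C[C@@]2(Oc3cc(O)cc(O)c31)[C@@H]1CC[C@@H](C1)C2(C)C | intermediate
17 | 6,8-bis(dimethyliminiomethyl) derivative of 16, dichloride | CC(C)C[C@H]1C[C@@]2(Oc3c(C=[N+](C)C)c(O)c(C=[N+](C)C)c(O)c31)[C@@H]1CC[C@@H](C1)C2(C)C.[Cl-].[Cl-] | intermediate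
18 | (1′R,2R,4S,4′S)-5,7-dihydroxy-3′,3′-dimethyl-4-(2-methylpropyl)-3,4-dihydrospiro[chromene-2,2′-bicyclo[2.2.1]heptane]-6,8-dicarbaldehyde | CC(C)C[C@H]1C[C@@]2(Oc3c(C=O)c(O)c(C=O)c(O)c31)[C@@H]1CC[C@@H](C1)C2(C)C | target

Total step count: 10. Longest linear sequence: 8 (steps 1–4 and 7–10).

Steps most likely to fail

Step 7. Transmetalation from the crowded alkenyl–aluminium centre to palladium may be slower than protodemetalation, so that only the uncoupled (E)-allylic alcohol is returned. In the fallback the polarity of the coupling is reversed. Setting out from 13, the alanate is quenched with iodine at −78 °C to the (Z)-γ-iodo allylic alcohol F1. From 12, zinc insertion (Zn, LiCl, THF) gives the arylzinc iodide F2. Negishi coupling of the two (Pd2(dba)3, SPhos, THF, 50 °C) proceeds with retention and comes back to the route at 14.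

Step 10. Acid released in the Vilsmeier medium may ionise the tertiary C2′–O bond, with loss of the spiro configuration through skeletal shifts, or the second formylation may stall on the deactivated ring. In the fallback, setting out from 16, both formyl groups are introduced under basic conditions by magnesium-phenoxide-directed ortho-formylation (Casnati–Skattebøl: MgCl2, Et3N, paraformaldehyde, MeCN, reflux). Hydroxymethylation and hydride transfer to formaldehyde replace the iminium electrophile. The fallback comes back at 18 and makes no new compound (F0).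

Step 9. The trisubstituted, doubly flanked C3=C4 bond may resist adsorption on palladium, so that allylic C2′–O hydrogenolysis or loss of facial selectivity takes over. In the fallback, setting out from 15, a manganese-catalysed hydrogen-atom-transfer hydrogenation (Mn(dpm)3, PhSiH3, t-BuOOH, i-PrOH, rt) adds a hydrogen atom to C3. The C4 benzylic radical then takes its hydrogen from the open C1′–H face, giving the dibenzyl chroman F3. Hydrogenolysis (H2, Pd/C, EtOAc) removes the benzyl groups and comes back at 16.

Further compounds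
F1 | step 7 | (1R,2S,4S)-2-exo-[(Z)-2-iodo-4-methylpent-1-enyl]-3,3-dimethylbicyclo[2.2.1]heptan-2-endo-ol | CC(C)C/C(I)=C/[C@@]1(O)[C@@H]2CC[C@@H](C2)C1(C)C
F2 | step 7 | [2,4-bis(benzyloxy)-6-fluorophenyl]zinc iodide | I[Zn]c1c(F)cc(OCc2ccccc2)cc1OCc1ccccc1
F0 | step 10 | none | none
F3 | step 9 | (1′R,2R,4S,4′S)-5,7-bis(benzyloxy)-3′,3′-dimethyl-4-(2-methylpropyl)-3,4-dihydrospiro[chromene-2,2′-bicyclo[2.2.1]heptane] | CC(C)C[C@H]1C[C@@]2(Oc3cc(OCc4ccccc4)cc(OCc4ccccc4)c31)[C@@H]1CC[C@@H](C1)C2(C)C
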